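Gentiside K, an achiral ester, is cut at its carbonyl carbon: this one-carbon unit lies between C1 of the benzene ring (the carbon beside the oxygen-bearing C2 and C3) and the oxygen of the unbranched C24 chain, so carbon monoxide can provide it. Benzylation of 3-bromocatechol 1 with benzyl bromide 2 gives the precursor 3, a 1,2-bis(benzyloxy)benzene carrying bromine at the future C1. One palladium-catalysed alkoxycarbonylation then unites 3, CO 4 and 1-tetracosanol 5, making the C1–C(=O) and C(=O)–O bonds of ester 6 in a single operation without closing a ring. Hydrogenolysis of the two benzyl ethers releases target 7.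

Key step: step 2

Assumption: the target has no stereocentre, stereogenic double bond or axis, so "single enantiomer" is read as the one achiral compound drawn and no step has to control configuration. Benzyl ethers are kept on the catechol because they are inert to Pd(0)/CO/amine at 95 °C and leave under neutral hydrogenolysis that spares the alkyl ester.

Step 1
Reactants: 1 3-bromocatechol (3-bromobenzene-1,2-diol); 2 benzyl bromide
Product: 3 1,2-bis(benzyloxy)-3-bromobenzene
Conditions: BnBr (2.4 equiv), K2CO3 (3 equiv), DMF, N2, 60 °C
Reagents that add atoms: benzyl bromide (2), BrCc1ccccc1
Why: Double Williamson ether synthesis, in which carbonate generates the phenoxides and these displace bromide from the benzylic halide by SN2 in DMF, while the aryl C–Br bond is untouched and the nitrogen atmosphere guards the catecholate against oxidation.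

Step 2
Reactants: 3 1,2-bis(benzyloxy)-3-bromobenzene; 4 carbon monoxide; 5 1-tetracosanol
Product: 6 tetracosyl 2,3-bis(benzyloxy)benzoate
Conditions: Pd(OAc)2 (3 mol %), Xantphos (6 mol %), Et3N (3 equiv), CO (1 atm, balloon), 5 (1.1 equiv), toluene, 95 °C
Reagents that add atoms: carbon monoxide (4), [C-]#[O+]; 1-tetracosanol (5), CCCCCCCCCCCCCCCCCCCCCCCCO
Why: Pd(0)–Xantphos inserts into the C1–Br bond of 3, CO then binds and migrates into the aryl–Pd bond to give an aroyl-palladium(II) bromide, and triethylamine-assisted attack of 5 on this acyl complex releases ester 6 and regenerates Pd(0). The closest known reaction type is the Heck-type alkoxycarbonylation of aryl bromides under one atmosphere of CO with a wide-bite-angle diphosphine. No ring is closed and no stereocentre is formed, so neither a mode of closure nor stereocontrol arises. The step needs chemoselectivity for carbonylative esterification over direct C–O coupling to the aryl ether and over hydrodebromination, and it needs the carboxyl group at one defined ring position. The CO atmosphere and the Xantphos ligand favour the acyl complex and its alcoholysis, the bromine of 3 fixes the carboxyl at C1 beside the two oxygenated carbons, and the benzyl ethers keep the catechol oxygens from chelating palladium or competing as nucleophiles. Toluene at 95 °C keeps the waxy alcohol dissolved so that it can be used close to stoichiometry.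

Step 3
Reactants: 6 tetracosyl 2,3-bis(benzyloxy)benzoate
Product: 7 Gentiside K (tetracosyl 2,3-dihydroxybenzoate)
Conditions: H2 (1 atm), 10% Pd/C, THF, 40 °C
Reagents that add atoms: none
Why: Heterogeneous catalytic hydrogenolysis cleaves both benzylic C–O bonds as toluene while the primary alkyl ester and the arene are inert at 1 atm, warm THF keeps the waxy substrate and product dissolved, and the product is the achiral target with no stereocentre to set.

Compound list
1 | 3-bromocatechol (3-bromobenzene-1,2-diol) | Oc1cccc(Br)c1O | starting material
2 | benzyl bromide | BrCc1ccccc1 | starting material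
3 | 1,2-bis(benzyloxy)-3-bromobenzene | Brc1cccc(OCc2ccccc2)c1OCc1ccccc1 | intermediate
4 | carbon monoxide | [C-]#[O+] | starting material
5 | 1-tetracosanol | CCCCCCCCCCCCCCCCCCCCCCCCO | starting material
6 | tetracosyl 2,3-bis(benzyloxy)benzoate | CCCCCCCCCCCCCCCCCCCCCCCCOC(=O)c1cccc(OCc2ccccc2)c1OCc1ccccc1 | intermediate
7 | Gentiside K (tetracosyl 2,3-dihydroxybenzoate, achiral) | CCCCCCCCCCCCCCCCCCCCCCCCOC(=O)c1cccc(O)c1O | target

Total step count: 3
Longest linear sequence: 3 steps (1 → 3 → 6 → 7)

Steps most likely to fail

Step 2. Oxidative addition into the electron-rich, ortho-alkoxylated aryl bromide may be slow. Capture of the acyl complex by the dilute long-chain alcohol may also lag, which would let hydrodebromination and catalyst decomposition take over. The fallback sets out from 3 and gives up the carbonylation in favour of organolithium chemistry. Bromine–lithium exchange (n-BuLi, THF, −78 °C) should give [2,3-bis(benzyloxy)phenyl]lithium F1 (not isolated). Quenching with dry CO2 and acidifying with aqueous HCl should give 2,3-bis(benzyloxy)benzoic acid F2. Steglich esterification of F2 with 5 (EDC·HCl, DMAP, CH2Cl2–THF, 35 °C) comes back to the route at 6.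

Step 3. Hydrogenolysis may stop part-way through catalyst poisoning by phosphine or bromide traces carried over from step 2, or through deposition of waxy material on the catalyst surface. The fallback sets out from 6 and replaces reduction by Lewis-acid dealkylation: BCl3 (4 equiv) with pentamethylbenzene as benzyl-cation scavenger in CH2Cl2 at −78 °C, then aqueous work-up. These conditions spare alkyl esters and should give 7 directly; no new compound is made on this way (F0).

Step 1. The catecholate may oxidise under base, and the second alkylation may stall at the hindered oxygen flanked by bromine and the first benzyloxy group. The fallback sets out from 1 and masks both oxygens at once, without base, as a cyclic ketal. Heating 1 with dichlorodiphenylmethane (ClC(Cl)(c1ccccc1)c1ccccc1, neat, 160 °C) should give 4-bromo-2,2-diphenyl-1,3-benzodioxole F3. The same alkoxycarbonylation with 4 and 5 (Pd(OAc)2, Xantphos, Et3N, toluene, 95 °C) should give tetracosyl 2,2-diphenyl-1,3-benzodioxole-4-carboxylate F4. Hydrogenolysis of the diphenylmethylene ketal (H2, Pd(OH)2/C, THF–MeOH, 40 °C) comes back to the route at 7.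

Further compounds
F1 | step 2 | [2,3-bis(benzyloxy)phenyl]lithium (not isolated) | [Li]c1cccc(OCc2ccccc2)c1OCc1ccccc1
F2 | step 2 | 2,3-bis(benzyloxy)benzoic acid | OC(=O)c1cccc(OCc2ccccc2)c1OCc1ccccc1
F0 | step 3 | none | none
F3 | step 1 | 4-bromo-2,2-diphenyl-1,3-benzodioxole | Brc1cccc2OC(c3ccccc3)(c3ccccc3)Oc12
F4 | step 1 | tetracosyl 2,2-diphenyl-1,3-benzodioxole-4-carboxylate | CCCCCCCCCCCCCCCCCCCCCCCCOC(=O)c1cccc2OC(c3ccccc3)(c3ccccc3)Oc12
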